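**Retrosynthetic overview**

1. The coumarin ether is made last by Mitsunobu coupling at C11–OH; the C3 ketone comes from the allylic C3–O of the cycloadduct, and the C6 acetate and the C7=C8 bond from its C6 ketone.
2. Rings A and B are closed together by an intramolecular Diels–Alder reaction of an acyclic trienone: diene C3=C2–C1=C10 (O3 as silyl enol ether) and dienophile C4=C5 of a β,β-dimethyl enone (C6=O), forming C3–C4 and C5–C10.
3. Enabling feature: in ring A the carbonyl carbon C3 is bonded to the quaternary C4(CH3)2, and the ring-fusion bond C5–C10 lies 1,4 to it across C1–C2; the ring B oxygen sits on C6 next to C5, so O3 can end a 1-oxy-diene and C6=O can activate C4=C5.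
4. Acyclic precursor: C9 by Johnson–Claisen chirality transfer from (R)-but-3-yn-2-ol; a temporary C8 methyl stereocentre (steers the cycloaddition, erased later) by cuprate addition and copper hydride reduction of an ynoate; the enone by Weinreb ketone synthesis.
5. Ring order: no carbocycle before step 13; rings A and B form simultaneously.

Key step: step 13

Remark on the chemistry: drimane numbering is used for all intermediates (ring A = C1–C5, C10; ring B = C5–C10; C11 = CH2O on C9; C12 = methyl on C8), and hydride addition to the 7-en-6-one (step 15) is assumed to occur anti to the axial C4 and C10 methyl groups.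

**Route**

Step 1
Reactants: 1 (R)-but-3-yn-2-ol; 2 (bromoethynyl)triisopropylsilane
Product: 3 (2R)-6-(triisopropylsilyl)hexa-3,5-diyn-2-ol
Conditions: CuCl (5 mol %), NH2OH·HCl, 30% aq. n-BuNH2, Et2O, 0 °C
Reagents that add atoms: none
Why: Cadiot–Chodkiewicz coupling of the terminal alkyne with the bromoalkyne should give the unsymmetrical diyne without touching the carbinol stereocentre.

Step 2
Reactants: 3 (2R)-6-(triisopropylsilyl)hexa-3,5-diyn-2-ol
Product: 4 (2R,3E)-6-(triisopropylsilyl)hex-3-en-5-yn-2-ol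
Conditions: LiAlH4, THF, 0 °C to rt; aq. work-up
Reagents that add atoms: none
Why: Hydroxyl-directed trans-hydroalumination reduces only the triple bond next to the carbinol and should give the E-enynol.

Step 3
Reactants: 4 (2R,3E)-6-(triisopropylsilyl)hex-3-en-5-yn-2-ol; 5 triethyl orthopropionate
Product: 7 ethyl (2RS,3S,4E)-2-methyl-3-[(triisopropylsilyl)ethynyl]hex-4-enoate, via mixed ketene acetal 6 (not isolated)
Conditions: EtCO2H (cat.), xylene, 140 °C, removal of EtOH
Reagents that add atoms: none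
Why: Johnson–Claisen [3,3] rearrangement through a chair with the carbinol methyl equatorial should transfer the C–O chirality suprafacially to the new C–C bond (future C9) and give the E-propenyl group; the α-methyl centre (future C10) forms as a mixture and is erased in step 8.

Step 4
Reactants: 7 ethyl (2RS,3S,4E)-2-methyl-3-[(triisopropylsilyl)ethynyl]hex-4-enoate
Product: 9 (3RS,4S)-3-methyl-4-[(triisopropylsilyl)ethynyl]oxolan-2-one, via hydroxy ester 8 (not isolated)
Conditions: O3, CH2Cl2/MeOH, −78 °C; NaBH4, −78 to 0 °C; 1 M HCl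
Reagents that add atoms: ozone, O=[O+][O-]
Why: Ozonolysis of the only alkene with reductive work-up should turn the propenyl group into the C11 hydroxymethyl group without a free, epimerisable aldehyde at C9, and the γ-hydroxy ester lactonises.

Step 5
Reactants: 9 (3RS,4S)-3-methyl-4-[(triisopropylsilyl)ethynyl]oxolan-2-one
Product: 10 (3RS,4S)-4-ethynyl-3-methyloxolan-2-one
Conditions: Bu4NF, THF, 0 °C
Reagents that add atoms: none
Why: Fluoride-induced C-desilylation frees the terminal alkyne before any silyl ether is present.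

Step 6
Reactants: 10 (3RS,4S)-4-ethynyl-3-methyloxolan-2-one
Product: 11 (4S)-4-ethynyl-3-methyloxolan-2-ol (lactol, mixture at C2 and C3)
Conditions: i-Bu2AlH, CH2Cl2, −78 °C
Reagents that add atoms: none
Why: Partial reduction of a γ-lactone at low temperature stops at the lactol.

Step 7
Reactants: 11 (4S)-4-ethynyl-3-methyloxolan-2-ol; 12 (triphenylphosphoranylidene)acetaldehyde
Product: 13 (2E,4RS,5S)-5-(hydroxymethyl)-4-methylhept-2-en-6-ynal
Conditions: toluene, 80 °C
Reagents that add atoms: none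
Why: Wittig olefination of the open hydroxy-aldehyde form with the stabilised formyl ylide should give the E-enal (two-carbon homologation to C2–C3).

Step 8
Reactants: 13 (2E,4RS,5S)-5-(hydroxymethyl)-4-methylhept-2-en-6-ynal
Product: 14 (3R,4E,6E)-7-[(tert-butyldimethylsilyl)oxy]-3-{[(tert-butyldimethylsilyl)oxy]methyl}-4-methylhepta-4,6-dien-1-yne
Conditions: TBSOTf (2.6 equiv), Et3N, CH2Cl2, −78 to 0 °C (crude 13 used at once)
Reagents that add atoms: tert-butyldimethylsilyl trifluoromethanesulfonate, CC(C)(C)[Si](C)(C)OS(=O)(=O)C(F)(F)F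
Why: O-silylation of the alcohol and soft enolisation (γ-deprotonation of the O-silylated enal) should give the 1-silyloxy diene with the bulky C9 branch trans to C2 at the new C10=C1 bond (least allylic strain), and prompt silylation forestalls oxa-Michael closure of 13.

Step 9
Reactants: 14 (3R,4E,6E)-7-[(tert-butyldimethylsilyl)oxy]-3-{[(tert-butyldimethylsilyl)oxy]methyl}-4-methylhepta-4,6-dien-1-yne
Product: 15 methyl (4S,5E,7E)-8-[(tert-butyldimethylsilyl)oxy]-4-{[(tert-butyldimethylsilyl)oxy]methyl}-5-methylocta-5,7-dien-2-ynoate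
Conditions: LDA, THF, −78 °C; ClCO2Me, −78 to −20 °C
Reagents that add atoms: methyl chloroformate, COC(=O)Cl
Why: C-acylation of the lithium acetylide gives the ynoate; silyl enol ethers tolerate LDA at low temperature.

Step 10
Reactants: 15 methyl (4S,5E,7E)-8-[(tert-butyldimethylsilyl)oxy]-4-{[(tert-butyldimethylsilyl)oxy]methyl}-5-methylocta-5,7-dien-2-ynoate
Product: 16 methyl (2Z,4S,5E,7E)-8-[(tert-butyldimethylsilyl)oxy]-4-{[(tert-butyldimethylsilyl)oxy]methyl}-3,5-dimethylocta-2,5,7-trienoate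
Conditions: Me2CuLi (from CuI and 2 MeLi), THF, −78 °C; MeOH, then aq. NH4Cl
Reagents that add atoms: lithium dimethylcuprate, [Li+].C[Cu-]C
Why: Syn-carbocupration (conjugate addition) of the ynoate at −78 °C places the new methyl cis to H, so the ester ends cis to C9 (Z).

Step 11
Reactants: 16 methyl (2Z,4S,5E,7E)-8-[(tert-butyldimethylsilyl)oxy]-4-{[(tert-butyldimethylsilyl)oxy]methyl}-3,5-dimethylocta-2,5,7-trienoate
Product: 17 methyl (3S,4R,5E,7E)-8-[(tert-butyldimethylsilyl)oxy]-4-{[(tert-butyldimethylsilyl)oxy]methyl}-3,5-dimethylocta-5,7-dienoate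
Conditions: Cu(OAc)2 (5 mol %), (R)-DTBM-SEGPHOS (5.5 mol %), (EtO)2MeSiH, t-BuOH, toluene, 0 °C to rt
Reagents that add atoms: none
Why: Ligand-controlled copper hydride 1,4-reduction of the β,β-disubstituted enoate should set the C8 methyl stereocentre (3S here); the ligand antipode is assigned by analogy with Z-β-methyl enoates, the other antipode giving the C8 epimer, and the electron-rich silyloxy diene is not an acceptor.

Step 12
Reactants: 17 methyl (3S,4R,5E,7E)-8-[(tert-butyldimethylsilyl)oxy]-4-{[(tert-butyldimethylsilyl)oxy]methyl}-3,5-dimethylocta-5,7-dienoate; 18 (2-methylprop-1-en-1-yl)magnesium bromide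
Product: 20 (6S,7R,8E,10E)-11-[(tert-butyldimethylsilyl)oxy]-7-{[(tert-butyldimethylsilyl)oxy]methyl}-2,6,8-trimethylundeca-2,8,10-trien-4-one, via Weinreb amide 19 (not isolated)
Conditions: MeNH(OMe)·HCl, i-PrMgCl, THF, −20 °C; then 18, −20 to 0 °C; cold aq. NH4Cl
Reagents that add atoms: none
Why: Weinreb ketone synthesis in one pot: the magnesium amide converts the ester into the N-methoxy-N-methylamide and the alkenyl Grignard adds once, the chelated adduct releasing the enone only on work-up.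

Step 13
Reactants: 20 (6S,7R,8E,10E)-11-[(tert-butyldimethylsilyl)oxy]-7-{[(tert-butyldimethylsilyl)oxy]methyl}-2,6,8-trimethylundeca-2,8,10-trien-4-one
Product: 21 (3S,5S,8S,9R,10S)-3,11-bis[(tert-butyldimethylsilyl)oxy]drim-1-en-6-one
Conditions: toluene (0.01 M), BHT (cat.), Et3N (cat.), sealed tube, 150 °C
Reagents that add atoms: none
Why: A thermal, concerted but asynchronous normal-demand [4+2] cycloaddition between the 1-silyloxy diene C3=C2–C1=C10 and the C4=C5 bond of the β,β-dimethyl enone (C6=O) should form C3–C4 and C5–C10 in one operation; the closest known class is the intramolecular Diels–Alder reaction of 1,7,9-decatrien-3-ones and of 1-silyloxy-1,3-dienes. Ring A closes as the six-membered cyclohexene of the [4+2] (C1=C2 remains), and ring B closes as a six-membered ketone through the four-atom tether C6–C7–C8–C9 in the fused (not bridged) mode. C10 and C5 are set by the exo (anti) transition state whose chair-like tether carries the C8 methyl and the C9 CH2OTBS group equatorial, so that the C10 methyl (Z on the diene terminus) becomes axial, cis to C11 and trans to H5; attack on the other diene face would place the C8 methyl 1,3-diaxial to the C10 methyl. C3 follows from the E enol ether (OTBS cis to C9) and C8 is temporary; both are erased later (steps 19 and 14). The step needs exo over endo selectivity, which dienes with a methyl on the tether-bearing terminus are expected to favour (trans-fused angular-methyl decalins), and bond formation at two fully substituted termini (C4, C10), which the donor-diene/enone pairing and the short tether should allow.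

Step 14
Reactants: 21 (3S,5S,8S,9R,10S)-3,11-bis[(tert-butyldimethylsilyl)oxy]drim-1-en-6-one
Product: 22 (3S,5S,9R,10S)-3,11-bis[(tert-butyldimethylsilyl)oxy]drima-1,7-dien-6-one
Conditions: IBX (3 equiv), DMSO/fluorobenzene, 70 °C
Reagents that add atoms: none
Why: IBX dehydrogenation of the ketone via its enol can only introduce C7=C8, because the other α-carbon (C5) has no β-hydrogen; this erases the temporary C8 stereocentre.

Step 15
Reactants: 22 (3S,5S,9R,10S)-3,11-bis[(tert-butyldimethylsilyl)oxy]drima-1,7-dien-6-one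
Product: 23 (3S,5S,6S,9R,10S)-3,11-bis[(tert-butyldimethylsilyl)oxy]drima-1,7-dien-6-ol (6-OH axial, cis to the C10 methyl)
Conditions: NaBH4, CeCl3·7H2O, MeOH/CH2Cl2, −40 °C
Reagents that add atoms: none
Why: Luche 1,2-reduction of the enone; hydride should add anti to the two syn-axial methyl groups (on C4 and C10), giving the axial 6S alcohol, the C6 epimer of what the target needs.

Step 16
Reactants: 23 (3S,5S,6S,9R,10S)-3,11-bis[(tert-butyldimethylsilyl)oxy]drima-1,7-dien-6-ol
Product: 24 (3S,5S,6R,9R,10S)-3,11-bis[(tert-butyldimethylsilyl)oxy]drima-1,7-dien-6-ol (6-OH equatorial, trans to the C10 methyl)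
Conditions: Re2O7 (3 mol %), Et2O, 0 °C to rt
Reagents that add atoms: none
Why: Perrhenate-mediated reversible 1,3-transposition and ionisation of the allylic alcohol should equilibrate the strained axial carbinol to the thermodynamic isomer, the secondary C6 alcohol with the trisubstituted C7=C8 bond and equatorial OH (6R), oxygen returning to C6 on the face anti to the axial methyls.

Step 17
Reactants: 24 (3S,5S,6R,9R,10S)-3,11-bis[(tert-butyldimethylsilyl)oxy]drima-1,7-dien-6-ol
Product: 25 (3S,5S,6R,9R,10S)-3,11-bis[(tert-butyldimethylsilyl)oxy]drima-1,7-dien-6-yl acetate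
Conditions: Ac2O, pyridine, DMAP (cat.), CH2Cl2, rt
Reagents that add atoms: acetic anhydride, CC(=O)OC(C)=O
Why: DMAP-catalysed acylation of the unhindered equatorial alcohol, with retention at C6.

Step 18
Reactants: 25 (3S,5S,6R,9R,10S)-3,11-bis[(tert-butyldimethylsilyl)oxy]drima-1,7-dien-6-yl acetate
Product: 26 (3S,5S,6R,9R,10S)-3,11-dihydroxydrima-1,7-dien-6-yl acetate
Conditions: HF·pyridine, THF/pyridine, 0 °C to rt
Reagents that add atoms: none
Why: Buffered fluoride cleaves both silyl ethers and leaves the allylic acetate in place.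

Step 19
Reactants: 26 (3S,5S,6R,9R,10S)-3,11-dihydroxydrima-1,7-dien-6-yl acetate
Product: 27 (5S,6R,9R,10S)-11-hydroxy-3-oxodrima-1,7-dien-6-yl acetate
Conditions: MnO2 (activated, excess), CH2Cl2, rt
Reagents that add atoms: none
Why: MnO2 oxidises the allylic C3 alcohol chemoselectively; the non-allylic primary C11 alcohol is not touched.

Step 20
Reactants: 27 (5S,6R,9R,10S)-11-hydroxy-3-oxodrima-1,7-dien-6-yl acetate
Product: 28 (5S,6R,9R,10S)-11-hydroxy-3-oxodrim-7-en-6-yl acetate
Conditions: H2 (1 atm), RhCl(PPh3)3 (10 mol %), toluene/EtOH, rt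
Reagents that add atoms: none
Why: Homogeneous hydrogenation with RhCl(PPh3)3 should reduce only the disubstituted C1=C2 bond of the enone, not the hindered trisubstituted C7=C8 bond or the allylic acetate.

Step 21
Reactants: 28 (5S,6R,9R,10S)-11-hydroxy-3-oxodrim-7-en-6-yl acetate; 29 umbelliferone (7-hydroxy-2H-chromen-2-one)
Product: 30 7-{[(5S,6R,9R,10S)-6-acetoxy-3-oxodrim-7-en-11-yl]oxy}-2H-chromen-2-one (target)
Conditions: PPh3, DIAD, THF, 0 °C to rt
Reagents that add atoms: none
Why: Mitsunobu etherification of the primary C11 alcohol with the acidic phenol; no stereocentre is involved, and ketone and allylic acetate are inert.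

**Compound list**

1 | (R)-but-3-yn-2-ol | C[C@@H](O)C#C | starting material
2 | (bromoethynyl)triisopropylsilane | BrC#C[Si](C(C)C)(C(C)C)C(C)C | starting material
3 | (2R)-6-(triisopropylsilyl)hexa-3,5-diyn-2-ol | C[C@@H](O)C#CC#C[Si](C(C)C)(C(C)C)C(C)C | intermediate
4 | (2R,3E)-6-(triisopropylsilyl)hex-3-en-5-yn-2-ol | C[C@@H](O)/C=C/C#C[Si](C(C)C)(C(C)C)C(C)C | intermediate
5 | triethyl orthopropionate | CCC(OCC)(OCC)OCC | starting material
6 | 1-ethoxy-1-{[(2R,3E)-6-(triisopropylsilyl)hex-3-en-5-yn-2-yl]oxy}prop-1-ene (mixed ketene acetal) | CC=C(OCC)O[C@H](C)/C=C/C#C[Si](C(C)C)(C(C)C)C(C)C | intermediate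
7 | ethyl (2RS,3S,4E)-2-methyl-3-[(triisopropylsilyl)ethynyl]hex-4-enoate | CCOC(=O)C(C)[C@@H](C#C[Si](C(C)C)(C(C)C)C(C)C)/C=C/C | intermediate
8 | ethyl (2RS,3S)-3-(hydroxymethyl)-2-methyl-5-(triisopropylsilyl)pent-4-ynoate | CCOC(=O)C(C)[C@H](CO)C#C[Si](C(C)C)(C(C)C)C(C)C | intermediate
9 | (3RS,4S)-3-methyl-4-[(triisopropylsilyl)ethynyl]oxolan-2-one | CC1C(=O)OC[C@@H]1C#C[Si](C(C)C)(C(C)C)C(C)C | intermediate
10 | (3RS,4S)-4-ethynyl-3-methyloxolan-2-one | CC1C(=O)OC[C@@H]1C#C | intermediate
11 | (4S)-4-ethynyl-3-methyloxolan-2-ol | CC1C(O)OC[C@@H]1C#C | intermediate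
12 | (triphenylphosphoranylidene)acetaldehyde | O=CC=P(c1ccccc1)(c1ccccc1)c1ccccc1 | starting material
13 | (2E,4RS,5S)-5-(hydroxymethyl)-4-methylhept-2-en-6-ynal | O=C/C=C/C(C)[C@H](CO)C#C | intermediate
14 | (3R,4E,6E)-7-[(tert-butyldimethylsilyl)oxy]-3-{[(tert-butyldimethylsilyl)oxy]methyl}-4-methylhepta-4,6-dien-1-yne | C#C[C@@H](CO[Si](C)(C)C(C)(C)C)/C(C)=C/C=C/O[Si](C)(C)C(C)(C)C | intermediate
15 | methyl (4S,5E,7E)-8-[(tert-butyldimethylsilyl)oxy]-4-{[(tert-butyldimethylsilyl)oxy]methyl}-5-methylocta-5,7-dien-2-ynoate | COC(=O)C#C[C@@H](CO[Si](C)(C)C(C)(C)C)/C(C)=C/C=C/O[Si](C)(C)C(C)(C)C | intermediate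
16 | methyl (2Z,4S,5E,7E)-8-[(tert-butyldimethylsilyl)oxy]-4-{[(tert-butyldimethylsilyl)oxy]methyl}-3,5-dimethylocta-2,5,7-trienoate | COC(=O)/C=C(C)\[C@@H](CO[Si](C)(C)C(C)(C)C)/C(C)=C/C=C/O[Si](C)(C)C(C)(C)C | intermediate
17 | methyl (3S,4R,5E,7E)-8-[(tert-butyldimethylsilyl)oxy]-4-{[(tert-butyldimethylsilyl)oxy]methyl}-3,5-dimethylocta-5,7-dienoate | COC(=O)C[C@H](C)[C@@H](CO[Si](C)(C)C(C)(C)C)/C(C)=C/C=C/O[Si](C)(C)C(C)(C)C | intermediate
18 | (2-methylprop-1-en-1-yl)magnesium bromide | CC(C)=C[Mg]Br | starting material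
19 | (3S,4R,5E,7E)-8-[(tert-butyldimethylsilyl)oxy]-4-{[(tert-butyldimethylsilyl)oxy]methyl}-N-methoxy-N,3,5-trimethylocta-5,7-dienamide | CON(C)C(=O)C[C@H](C)[C@@H](CO[Si](C)(C)C(C)(C)C)/C(C)=C/C=C/O[Si](C)(C)C(C)(C)C | intermediate
20 | (6S,7R,8E,10E)-11-[(tert-butyldimethylsilyl)oxy]-7-{[(tert-butyldimethylsilyl)oxy]methyl}-2,6,8-trimethylundeca-2,8,10-trien-4-one | CC(C)=CC(=O)C[C@H](C)[C@@H](CO[Si](C)(C)C(C)(C)C)/C(C)=C/C=C/O[Si](C)(C)C(C)(C)C | intermediate
21 | (3S,5S,8S,9R,10S)-3,11-bis[(tert-butyldimethylsilyl)oxy]drim-1-en-6-one | O=C1C[C@H](C)[C@@H](CO[Si](C)(C)C(C)(C)C)[C@]2(C)C=C[C@H](O[Si](C)(C)C(C)(C)C)C(C)(C)[C@@H]12 | intermediate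
22 | (3S,5S,9R,10S)-3,11-bis[(tert-butyldimethylsilyl)oxy]drima-1,7-dien-6-one | O=C1C=C(C)[C@@H](CO[Si](C)(C)C(C)(C)C)[C@]2(C)C=C[C@H](O[Si](C)(C)C(C)(C)C)C(C)(C)[C@@H]12 | intermediate
23 | (3S,5S,6S,9R,10S)-3,11-bis[(tert-butyldimethylsilyl)oxy]drima-1,7-dien-6-ol | O[C@H]1C=C(C)[C@@H](CO[Si](C)(C)C(C)(C)C)[C@]2(C)C=C[C@H](O[Si](C)(C)C(C)(C)C)C(C)(C)[C@@H]12 | intermediate
24 | (3S,5S,6R,9R,10S)-3,11-bis[(tert-butyldimethylsilyl)oxy]drima-1,7-dien-6-ol | O[C@@H]1C=C(C)[C@@H](CO[Si](C)(C)C(C)(C)C)[C@]2(C)C=C[C@H](O[Si](C)(C)C(C)(C)C)C(C)(C)[C@@H]12 | intermediate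
25 | (3S,5S,6R,9R,10S)-3,11-bis[(tert-butyldimethylsilyl)oxy]drima-1,7-dien-6-yl acetate | CC(=O)O[C@@H]1C=C(C)[C@@H](CO[Si](C)(C)C(C)(C)C)[C@]2(C)C=C[C@H](O[Si](C)(C)C(C)(C)C)C(C)(C)[C@@H]12 | intermediate
26 | (3S,5S,6R,9R,10S)-3,11-dihydroxydrima-1,7-dien-6-yl acetate | CC(=O)O[C@@H]1C=C(C)[C@@H](CO)[C@]2(C)C=C[C@H](O)C(C)(C)[C@@H]12 | intermediate
27 | (5S,6R,9R,10S)-11-hydroxy-3-oxodrima-1,7-dien-6-yl acetate | CC(=O)O[C@@H]1C=C(C)[C@@H](CO)[C@]2(C)C=CC(=O)C(C)(C)[C@@H]12 | intermediate
28 | (5S,6R,9R,10S)-11-hydroxy-3-oxodrim-7-en-6-yl acetate | CC(=O)O[C@@H]1C=C(C)[C@@H](CO)[C@]2(C)CCC(=O)C(C)(C)[C@@H]12 | intermediate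
29 | umbelliferone (7-hydroxy-2H-chromen-2-one) | Oc1ccc2ccc(=O)oc2c1 | starting material
30 | 7-{[(5S,6R,9R,10S)-6-acetoxy-3-oxodrim-7-en-11-yl]oxy}-2H-chromen-2-one | CC(=O)O[C@@H]1C=C(C)[C@@H](COc2ccc3ccc(=O)oc3c2)[C@]2(C)CCC(=O)C(C)(C)[C@@H]12 | target

**Totals**

Total step count: 21. Longest linear sequence: 21 steps (fully linear from 1).

**Three steps most likely to fail**

Step 13 (intramolecular Diels–Alder). What may go wrong: poor exo/endo discrimination, or 1,5-hydrogen shift and geometric scrambling of the silyloxy diene at the temperature needed for two fully substituted termini. The fallback sets out from compound 16 and keeps the C7=C8 bond in the tether. The Z-enoate would be converted with MeNH(OMe)·HCl/i-PrMgCl into the Weinreb amide F1 and then with Grignard reagent 18 into the cross-conjugated Z-dienone F2. In this planar enone tether, A(1,2) strain with the C8 methyl holds the CH2OTBS group anti to the incoming diene, so the endo mode (favoured by mild Lewis acid, Eu(fod)3, toluene, rt to 60 °C) should give the cis-fused dienone F3 with C11 cis to the C10 methyl. Brief epimerisation at C5, α to the ketone (DBU cat. or basic alumina, short contact to spare the γ-hydrogen at C9), would bring the material back to the route at compound 22, bypassing steps 11 to 14.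

Step 16 (thermodynamic correction of C6). What may go wrong: dehydration of the allylic perrhenate to dienes, or incomplete stereochemical equilibration. The fallback sets out from compound 22 and is stereospecific. Weitz–Scheffer epoxidation (t-BuOOH, benzyltrimethylammonium hydroxide, THF) on the face anti to the axial methyls should give the epoxy ketone F4. Wharton transposition (N2H4·H2O, AcOH cat., MeOH) would give the tertiary allylic alcohol F5 with oxygen on C8 on that same face. Acetylation (Ac2O, DMAP, Et3N) to the tertiary acetate F6 and a suprafacial [3,3] acetate shift catalysed by PdCl2(MeCN)2 (divalent palladium) in THF would deliver compound 25 directly, where the route is rejoined.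

Step 11 (copper hydride reduction). What may go wrong: competing hydrocupration of the silyloxy diene, or low facial control at C8, which would later mis-steer the cycloaddition. The fallback sets out from compound 14 and forms the C8–methyl bond instead of the C8–H bond. Hydrozirconation with Cp2Zr(H)Cl followed by iodine would give the E-vinyl iodide F7. Methoxycarbonylation (Pd(PPh3)4 cat., CO, MeOH, Et3N) would give the E-enoate F8. Copper-catalysed asymmetric conjugate addition of MeMgBr (CuBr·SMe2, Josiphos ligand of the appropriate hand, t-BuOMe, −75 °C) would return to the route at compound 17.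

Further compounds
F1 | step 13 | (2Z,4S,5E,7E)-8-[(tert-butyldimethylsilyl)oxy]-4-{[(tert-butyldimethylsilyl)oxy]methyl}-N-methoxy-N,3,5-trimethylocta-2,5,7-trienamide | CON(C)C(=O)/C=C(C)\[C@@H](CO[Si](C)(C)C(C)(C)C)/C(C)=C/C=C/O[Si](C)(C)C(C)(C)C
F2 | step 13 | (5Z,7S,8E,10E)-11-[(tert-butyldimethylsilyl)oxy]-7-{[(tert-butyldimethylsilyl)oxy]methyl}-2,6,8-trimethylundeca-2,5,8,10-tetraen-4-one | CC(C)=CC(=O)/C=C(C)\[C@@H](CO[Si](C)(C)C(C)(C)C)/C(C)=C/C=C/O[Si](C)(C)C(C)(C)C
F3 | step 13 | (3S,5R,9R,10S)-3,11-bis[(tert-butyldimethylsilyl)oxy]drima-1,7-dien-6-one (cis-fused C5 epimer of 22) | O=C1C=C(C)[C@@H](CO[Si](C)(C)C(C)(C)C)[C@]2(C)C=C[C@H](O[Si](C)(C)C(C)(C)C)C(C)(C)[C@H]12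
F4 | step 16 | (3S,5S,7R,8R,9R,10S)-3,11-bis[(tert-butyldimethylsilyl)oxy]-7,8-epoxydrim-1-en-6-one | O=C1[C@@H]3O[C@]3(C)[C@@H](CO[Si](C)(C)C(C)(C)C)[C@]2(C)C=C[C@H](O[Si](C)(C)C(C)(C)C)C(C)(C)[C@@H]12
F5 | step 16 | (3S,5S,8S,9R,10R)-3,11-bis[(tert-butyldimethylsilyl)oxy]drima-1,6-dien-8-ol | C1=C[C@](C)(O)[C@@H](CO[Si](C)(C)C(C)(C)C)[C@]2(C)C=C[C@H](O[Si](C)(C)C(C)(C)C)C(C)(C)[C@@H]12
F6 | step 16 | (3S,5S,8S,9R,10R)-3,11-bis[(tert-butyldimethylsilyl)oxy]drima-1,6-dien-8-yl acetate | C1=C[C@](C)(OC(C)=O)[C@@H](CO[Si](C)(C)C(C)(C)C)[C@]2(C)C=C[C@H](O[Si](C)(C)C(C)(C)C)C(C)(C)[C@@H]12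
F7 | step 11 | (1E,3R,4E,6E)-7-[(tert-butyldimethylsilyl)oxy]-3-{[(tert-butyldimethylsilyl)oxy]methyl}-1-iodo-4-methylhepta-1,4,6-triene | I/C=C/[C@@H](CO[Si](C)(C)C(C)(C)C)/C(C)=C/C=C/O[Si](C)(C)C(C)(C)C
F8 | step 11 | methyl (2E,4R,5E,7E)-8-[(tert-butyldimethylsilyl)oxy]-4-{[(tert-butyldimethylsilyl)oxy]methyl}-5-methylocta-2,5,7-trienoate | COC(=O)/C=C/[C@@H](CO[Si](C)(C)C(C)(C)C)/C(C)=C/C=C/O[Si](C)(C)C(C)(C)C
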